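A direct plan would benzylate the phenol of methyl 3-hydroxy-4,5-dimethoxybenzoate A1, saponify to the acid A2 and esterify it with the ring A phenol to the aryl benzoate A3.
It would then methylenate the ester to the aryl 1-arylvinyl ether A4, close ring C by a Pd(OAc)2-catalysed oxidative carbonylative double C–H annulation with CO to the O-benzyl flavone A5, and debenzylate.
Weakest would be the carbonylative closure of ring C: it would be without precedent, would have to outrun collapse of the palladacycle to a 2-arylbenzofuran, and would be risked on the most advanced material.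
Next would be the ester methylenation: excess Cp2TiMe2 would be spent to make an enol ether that silica, or the acetic acid set free in the following step, would hydrolyse.
Third would be the benzyl on/off pair: with the saponification, three of six steps would add no skeletal bond, and the final hydrogenolysis could also reduce C2=C3 of the flavone.

Plan of the new route:
The retrosynthesis cuts C2–C1' first (ring C to ring B), then O1–C2 and C2–C3 of ring C. This leads back to commercial 2'-hydroxy-3',4'-dimethoxyacetophenone, one carbon from an amide acetal, and commercial 2,3-dimethoxyphenol.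
Ring A is bought with C4 and C3 attached, ring C is closed first to give 7,8-dimethoxychromone, and ring B is joined last as an intact, unprotected phenol. The flavone skeleton appears only in the target.
The feature used is that rings A and B both carry the 2,3-dimethoxyphenol pattern. Ring A is bonded ortho to its oxygen; ring B is bonded at C1', which is C5 of 2,3-dimethoxyphenol, its only ring C–H with no ortho substituent, so a sterically controlled C–H borylation marks exactly that site.
C2–H of ring C is the β-carbon of the vinylogous ester O1–C2=C3–C4=O, the one position that accepts an aryl–palladium bond and then loses its hydrogen.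
No protecting group is put on or taken off, no enol ether is made, no CO is used and C4=O arrives with the acetophenone, so none of the weak steps arises.

Key step: step 3

Remark: the target has no stereocentre. The aryl pinacol boronate is assumed to transmetalate directly to divalent palladium, as arylboronic esters do in base-free oxidative Heck reactions.

Step 1
Reactants: 1 2'-hydroxy-3',4'-dimethoxyacetophenone
Product: 3 7,8-dimethoxychromone (7,8-dimethoxy-4H-chromen-4-one), via enaminone 2 (not isolated)
Conditions: DMF-DMA (2.0 equiv), toluene, 100 °C, 4 h; evaporate; then conc. HCl (2 equiv), CH2Cl2, 40 °C, 1 h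
Reagents that add atoms: N,N-dimethylformamide dimethyl acetal, COC(OC)N(C)C
Why: Condensation of the methyl ketone with the amide acetal should give the (E)-enaminone 2, and acid then promotes conjugate addition of the ortho hydroxyl to the β-carbon with loss of dimethylamine (addition–elimination), the standard enaminone synthesis of 3-unsubstituted chromones, in which ring C can close only onto the single phenol oxygen.

Step 2
Reactants: 4 2,3-dimethoxyphenol
Product: 7 2,3-dimethoxy-5-(4,4,5,5-tetramethyl-1,3,2-dioxaborolan-2-yl)phenol, via aryl borate 5 (not isolated), via bis-borylated arene 6 (not isolated)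
Conditions: HBpin (3.0 equiv, the first 1.2 equiv at rt until H2 evolution stops), [Ir(OMe)(cod)]2 (1.5 mol %), 4,4'-di-tert-butyl-2,2'-bipyridine (dtbpy, 3 mol %), THF, 80 °C, 16 h; then MeOH, rt; SiO2
Reagents that add atoms: pinacolborane, [H]B1OC(C)(C)C(C)(C)O1
Why: Iridium-catalysed aromatic C–H borylation under steric control, in which pinacolborane first converts the phenol into the aryl borate 5 (a protecting group that needs no separate step), the tris(boryl) complex of trivalent iridium then activates C5–H, the only ring C–H with no ortho substituent (C4–H lies beside a methoxy group and C6–H beside the O-boryl group), and methanol finally cleaves the labile aryl O–B bond while the aryl pinacol boronate stays intact.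

Step 3
Reactants: 3 7,8-dimethoxychromone; 7 2,3-dimethoxy-5-(4,4,5,5-tetramethyl-1,3,2-dioxaborolan-2-yl)phenol (1.5 equiv)
Product: 9 3'-hydroxy-4',5',7,8-tetramethoxyflavone, via palladium enolate 8 (not isolated)
Conditions: Pd(OCOCF3)2 (10 mol %), 6,6'-dimethyl-2,2'-bipyridine (12 mol %), O2 (1 atm), DMSO, 80 °C, 24 h
Reagents that add atoms: none
Why: Transmetalation from boron should give an aryl complex of divalent palladium, which adds across C2=C3 of 3 with the aryl group going to C2 to give the palladium enolate 8; β-hydride elimination from its C3-bound form (after epimerisation through the oxygen-bound enolate, as cyclic enones require) removes the C2 hydrogen, and O2 returns zerovalent palladium to divalent palladium. The closest known reaction type is the oxidative Heck coupling of chromones with arylboronic acids to flavones, applied here to an aryl pinacol boronate carrying a free phenol. No ring is closed: rings A and C enter as the chromone, ring B as the boronate, and only the C2–C1' bond is formed. No stereocentre is set, since C2 is sp3 only in 8 and returns to sp2. The C2 over C3 selectivity on ring C follows from the polarity of the vinylogous ester O1–C2=C3–C4=O (aryl to the β-carbon, palladium α to the carbonyl), and the site on ring B was fixed by the C–B bond made in step 2, so the meta hydroxyl needs no protection. Any flavanone formed by protonation of 8 should be dehydrogenated to the same flavone by Pd(OCOCF3)2/DMSO/O2 at 80 °C, so both pathways should converge on 9.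

**Compound list**
1 | 2'-hydroxy-3',4'-dimethoxyacetophenone | CC(=O)c1ccc(OC)c(OC)c1O | starting material
2 | (E)-3-(dimethylamino)-1-(2-hydroxy-3,4-dimethoxyphenyl)prop-2-en-1-one | CN(C)/C=C/C(=O)c1ccc(OC)c(OC)c1O | intermediate
3 | 7,8-dimethoxychromone (7,8-dimethoxy-4H-chromen-4-one) | COc1ccc2c(=O)ccoc2c1OC | intermediate
4 | 2,3-dimethoxyphenol | COc1cccc(O)c1OC | starting material
5 | 2-(2,3-dimethoxyphenoxy)-4,4,5,5-tetramethyl-1,3,2-dioxaborolane | COc1cccc(OB2OC(C)(C)C(C)(C)O2)c1OC | intermediate
6 | 2-[2,3-dimethoxy-5-(4,4,5,5-tetramethyl-1,3,2-dioxaborolan-2-yl)phenoxy]-4,4,5,5-tetramethyl-1,3,2-dioxaborolane | COc1cc(B2OC(C)(C)C(C)(C)O2)cc(OB2OC(C)(C)C(C)(C)O2)c1OC | intermediate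
7 | 2,3-dimethoxy-5-(4,4,5,5-tetramethyl-1,3,2-dioxaborolan-2-yl)phenol | COc1cc(B2OC(C)(C)C(C)(C)O2)cc(O)c1OC | intermediate
8 | racemic palladium enolate from addition of the aryl–palladium bond across C2=C3 of 3, divalent palladium on the enolate oxygen, in equilibrium with its C3-bound form (ancillary ligands omitted) | COc1cc(C2C=C(O[Pd])c3ccc(OC)c(OC)c3O2)cc(O)c1OC | intermediate
9 | 3'-hydroxy-4',5',7,8-tetramethoxyflavone [2-(3-hydroxy-4,5-dimethoxyphenyl)-7,8-dimethoxy-4H-chromen-4-one] | COc1cc(-c2cc(=O)c3ccc(OC)c(OC)c3o2)cc(O)c1OC | target

Total step count: 3. Longest linear sequence: 2 steps (step 1 then step 3, or step 2 then step 3).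

Steps most likely to fail:

Step 3. The palladium enolate may be protonated faster than it loses hydride and the follow-up dehydrogenation may stall; the boronate may be lost to oxidative homocoupling or oxidation to the phenol before it adds; or the pinacol ester may transmetalate too slowly. The fallback sets out from 3 and 7 and returns at 9. A redox-neutral conjugate addition with [Rh(OH)(cod)]2 (3 mol %, monovalent rhodium) in 1,4-dioxane/H2O at 60 °C should give racemic 3'-hydroxy-4',5',7,8-tetramethoxyflavanone F1. A separate dehydrogenation with I2 (10 mol %) in DMSO at 120 °C should then give 9. Arylation and oxidation are thereby uncoupled, and no oxidant is present while the boronate is in the flask.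

Step 2. Site selectivity may erode through borylation at C6 guided by the O-boryl group, or the catalyst may be deactivated by free phenol before O-borylation is complete. The fallback sets out from 4 and returns at 7. Silylation with TBSCl and imidazole in DMF should give tert-butyl(2,3-dimethoxyphenoxy)dimethylsilane F2, whose bulky silyl ether shields C6. Borylation with B2pin2 (1.0 equiv), [Ir(OMe)(cod)]2 and dtbpy in THF at 80 °C should give tert-butyl[2,3-dimethoxy-5-(4,4,5,5-tetramethyl-1,3,2-dioxaborolan-2-yl)phenoxy]dimethylsilane F3. Cleavage of the aryl silyl ether with K2CO3 in MeOH at rt should then give 7.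

Step 1. The amide acetal may O-methylate the phenol at high temperature, which would block ring closure, or the enaminone may hydrolyse back to the ketone during the acid stage. The fallback sets out from 1 and returns at 3. Claisen condensation of 1 with ethyl formate (NaH, THF, 0 °C to rt) should give the cyclic hemiacetal 2-hydroxy-7,8-dimethoxychroman-4-one F4. Acid-catalysed dehydration (cat. H2SO4, AcOH, 60 °C) should then give 3.

Further compounds
F1 | step 3 | racemic 3'-hydroxy-4',5',7,8-tetramethoxyflavanone | COc1cc(C2CC(=O)c3ccc(OC)c(OC)c3O2)cc(O)c1OC
F2 | step 2 | tert-butyl(2,3-dimethoxyphenoxy)dimethylsilane | COc1cccc(O[Si](C)(C)C(C)(C)C)c1OC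
F3 | step 2 | tert-butyl[2,3-dimethoxy-5-(4,4,5,5-tetramethyl-1,3,2-dioxaborolan-2-yl)phenoxy]dimethylsilane | COc1cc(B2OC(C)(C)C(C)(C)O2)cc(O[Si](C)(C)C(C)(C)C)c1OC
F4 | step 1 | racemic 2-hydroxy-7,8-dimethoxychroman-4-one | COc1ccc2C(=O)CC(O)Oc2c1OC
A1 | direct plan | methyl 3-hydroxy-4,5-dimethoxybenzoate | COC(=O)c1cc(O)c(OC)c(OC)c1
A2 | direct plan | 3-(benzyloxy)-4,5-dimethoxybenzoic acid | OC(=O)c1cc(OCc2ccccc2)c(OC)c(OC)c1
A3 | direct plan | 2,3-dimethoxyphenyl 3-(benzyloxy)-4,5-dimethoxybenzoate | COc1cccc(OC(=O)c2cc(OCc3ccccc3)c(OC)c(OC)c2)c1OC
A4 | direct plan | 1-(benzyloxy)-5-[1-(2,3-dimethoxyphenoxy)ethenyl]-2,3-dimethoxybenzene | C=C(Oc1cccc(OC)c1OC)c1cc(OCc2ccccc2)c(OC)c(OC)c1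
A5 | direct plan | 3'-(benzyloxy)-4',5',7,8-tetramethoxyflavone | COc1cc(-c2cc(=O)c3ccc(OC)c(OC)c3o2)cc(OCc2ccccc2)c1OC
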